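Numbering: ring C1 (CH bearing ketone carbon C7), C2 (CH2), C3 (=CH), C4 (=C bearing CH3), C5 (CH bearing the prenyl chain C1′–C3′), C6 (CH bearing phenyl).
Retrosynthetic cuts, in order: aryl–C7 (aryllithium + aldehyde), ring bond C4–C5 (vinyl radical + diene), C1–C6 ([3,3] shift), the allylic ester C–O bond, and the bond between the acetate α-carbon (later C1) and C2.
Enabling feature: C4 is an sp2 ring carbon bonded directly to C5, and the prenyl group on C5 is an allyl radical capped with hydrogen. A C4 vinyl radical closing on the near end of a 4-methylpenta-1,3-dienyl unit on C6 therefore makes the only carbocycle and the prenyl chain together.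
Forward order: two fragments are esterified, an Ireland–Claisen rearrangement builds the acyclic chain, the radical step closes the cyclohexene, and the arene is attached last.
Stereochemistry: an asymmetric alkynylation of an aldehyde sets one carbinol centre (the cross-conjugated dienone is avoided because its two alkenyl arms are too alike for a reduction catalyst). A chair Ireland–Claisen relays this centre into C1 and C6 (anti), C6 directs C5 in the ring closure, and the C1 epimer required is also the thermodynamic one.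

Key step: step 10

Assumption: (R)-BINOL is taken to give the (S)-alcohol 4, by analogy with alkynyl transfer to aryl aldehydes. The configuration is to be checked by Mosher ester analysis, and (S)-BINOL is used if the sense proves opposite.

Step 1
Reactants: 1 phenylacetylene; 2 3-methylbut-2-enal
Product: 4 (3S)-5-methyl-1-phenylhex-4-en-1-yn-3-ol, via ethyl(phenylethynyl)zinc 3 (not isolated)
Conditions: Et2Zn, PhMe, reflux; (R)-BINOL (20 mol %), Ti(OiPr)4 (50 mol %), CH2Cl2, rt; then 2, rt
Reagents that add atoms: diethylzinc, CC[Zn]CC (zinc and one ethyl group, found in 3 only)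
Why: Catalytic asymmetric alkynylzinc addition (BINOL–Ti(IV) type), established for phenylacetylene and α,β-unsaturated aldehydes, adds 1,2 only, and the chiral titanium complex selects the aldehyde face that sets the carbinol centre.

Step 2
Reactants: 4 (3S)-5-methyl-1-phenylhex-4-en-1-yn-3-ol
Product: 6 (1E,3R)-5-methyl-1-phenylhexa-1,4-dien-3-ol, via cyclic alkenylalanate 5 (not isolated)
Conditions: Red-Al, THF, 0 °C → rt; aq. Rochelle salt
Reagents that add atoms: Red-Al, [Na+].[AlH2-](OCCOC)OCCOC (aluminium, its alkoxide ligands and sodium, found in 5 only)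
Why: Alkoxide-directed trans-hydroalumination of a propargylic alcohol gives a five-membered alanate whose protonolysis leaves only the E styryl alkene, while the isolated alkene and the stereocentre are untouched (S becomes R only through CIP ranking).

Step 3
Reactants: 7 but-2-yn-1-ol
Product: 9 (2Z)-3-iodobut-2-en-1-ol, via cyclic alkenylalanate 8 (not isolated)
Conditions: Red-Al, Et2O, 0 °C → rt; then I2, THF, −78 → 0 °C
Reagents that add atoms: iodine, II; Red-Al, [Na+].[AlH2-](OCCOC)OCCOC (aluminium, its alkoxide ligands and sodium, found in 8 only)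
Why: The same directed trans-hydroalumination places aluminium on C3 cis to the CH2O group, and iodinolysis of the C–Al bond with retention gives the Z iodoalkene as one regioisomer.

Step 4
Reactants: 9 (2Z)-3-iodobut-2-en-1-ol
Product: 10 (2Z)-1-bromo-3-iodobut-2-ene
Conditions: CBr4, PPh3, CH2Cl2, 0 °C
Reagents that add atoms: tetrabromomethane, BrC(Br)(Br)Br
Why: The Appel reaction converts the primary allylic alcohol into the bromide by SN2 displacement of the oxyphosphonium group under neutral conditions that leave the iodoalkene geometry intact.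

Step 5
Reactants: 10 (2Z)-1-bromo-3-iodobut-2-ene; 11 tert-butyl acetate
Product: 13 tert-butyl (4Z)-5-iodohex-4-enoate, via lithium enolate 12 (not isolated)
Conditions: LDA, THF, −78 °C; then 10, DMPU, −78 → −20 °C
Reagents that add atoms: lithium diisopropylamide, [Li+].CC(C)[N-]C(C)C (lithium, found in 12 only)
Why: This is an ester enolate alkylation in which the preformed, self-condensation-resistant tert-butyl acetate enolate displaces the reactive primary allylic bromide by SN2 and the vinylic iodide stays inert.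

Step 6
Reactants: 13 tert-butyl (4Z)-5-iodohex-4-enoate
Product: 14 (4Z)-5-iodohex-4-enoic acid
Conditions: TFA, CH2Cl2, 0 °C → rt
Reagents that add atoms: none
Why: Acidolysis of the tert-butyl ester (E1 loss of isobutene) frees the acid without base, and the iodine-deactivated alkene should tolerate brief exposure to TFA.

Step 7
Reactants: 6 (1E,3R)-5-methyl-1-phenylhexa-1,4-dien-3-ol; 14 (4Z)-5-iodohex-4-enoic acid
Product: 15 (1E,3R)-5-methyl-1-phenylhexa-1,4-dien-3-yl (4Z)-5-iodohex-4-enoate
Conditions: DCC, DMAP (cat.), CH2Cl2, 0 °C → rt; Et3N-deactivated silica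
Reagents that add atoms: none
Why: In the Steglich esterification the acyl group is transferred to the O–H bond under neutral conditions, so the ionisation-prone doubly allylic C–O bond and its configuration are not disturbed.

Step 8
Reactants: 15 (1E,3R)-5-methyl-1-phenylhexa-1,4-dien-3-yl (4Z)-5-iodohex-4-enoate
Product: 19 (2R,3R,4E)-2-[(2Z)-3-iodobut-2-en-1-yl]-7-methyl-3-phenylocta-4,6-dienoic acid, via lithium E(O)-enolate 16 (not isolated), via silyl ketene acetal 17 (not isolated), via trimethylsilyl ester 18 (not isolated)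
Conditions: LDA, THF, −78 °C; TMSCl, −78 °C → rt; then dilute aq. HCl
Reagents that add atoms: lithium diisopropylamide, [Li+].CC(C)[N-]C(C)C (lithium, found in 16 only); chlorotrimethylsilane, C[Si](C)(C)Cl (silyl group, found in 17 and 18 only)
Why: In this Ireland–Claisen rearrangement LDA in THF without polar cosolvent gives the E(O)-enolate, whose silyl ketene acetal reacts through a chair with the 2-methylpropenyl group equatorial, so the (R)-carbinol centre is relayed suprafacially into anti (2R,3R) C1/C6 and an E C5=C1′ bond, the styryl arm being preferred because the other arm would have to build a quaternary carbon with an axial methyl group.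

Step 9
Reactants: 19 (2R,3R,4E)-2-[(2Z)-3-iodobut-2-en-1-yl]-7-methyl-3-phenylocta-4,6-dienoic acid
Product: 20 methyl (2R,3R,4E)-2-[(2Z)-3-iodobut-2-en-1-yl]-7-methyl-3-phenylocta-4,6-dienoate
Conditions: MeI, K2CO3, DMF, rt
Reagents that add atoms: iodomethane, CI
Why: SN2 O-alkylation of the carboxylate uses a base too weak to enolise the ester, so C1 and C6 keep their configuration.

Step 10
Reactants: 20 methyl (2R,3R,4E)-2-[(2Z)-3-iodobut-2-en-1-yl]-7-methyl-3-phenylocta-4,6-dienoate
Product: 21 methyl (1R,5R,6R)-4-methyl-5-(3-methylbut-2-en-1-yl)-6-phenylcyclohex-3-ene-1-carboxylate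
Conditions: Bu3SnH (syringe pump), AIBN (cat.), degassed PhH (ca. 5 mM), reflux
Reagents that add atoms: none
Why: Bu3Sn• abstracts iodine from 20 to give the bent, rapidly inverting σ-vinyl radical at C4, which adds to C5, the near terminus of the 4-methylpenta-1,3-dienyl unit, and the resulting C1′–C3′ allyl radical abstracts hydrogen from Bu3SnH at C1′ to release the prenyl group and the chain-carrying stannyl radical. The closest known reaction type is the tin hydride-mediated cyclisation of alkenyl halides through vinyl radicals onto alkenes and conjugated dienes. The one ring closes 6-exo-trig with C3=C4 carried unchanged into the new cyclohexene, 7-endo attack at C1′ being disfavoured because it would forgo allylic delocalisation. C5 is the only new stereocentre and is controlled by C6: in the chair-like transition state the C1 ester and C6 phenyl groups are equatorial and C6–H eclipses C5=C1′ (minimal A(1,3) strain), so the tethered radical reaches the diene face anti to phenyl and the side chain ends up equatorial and trans to phenyl (5R), while C1 and C6 are untouched. Ring closure has to outrun 1,5-hydrogen transfer from C6 and direct reduction, which is served by the high radical affinity of a diene terminus, by the in-plane position of C6–H in the reactive rotamer (no overlap with the diene π system, bent C–H–C geometry across the cis C3=C4 bond) and by slow stannane addition at high dilution. Hydrogen delivery at secondary C1′ rather than tertiary C3′ is favoured by lower hindrance and by formation of the trisubstituted alkene.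

Step 11
Reactants: 21 methyl (1R,5R,6R)-4-methyl-5-(3-methylbut-2-en-1-yl)-6-phenylcyclohex-3-ene-1-carboxylate
Product: 22 (1R,5R,6R)-4-methyl-5-(3-methylbut-2-en-1-yl)-6-phenylcyclohex-3-ene-1-carbaldehyde
Conditions: DIBAL-H, PhMe, −78 °C; aq. Rochelle salt
Reagents that add atoms: none
Why: Partial ester reduction stops at the aluminium hemiacetal, which is stable at −78 °C on this α-branched ester and collapses only on work-up, and the equatorial aldehyde formed is also the favoured C1 epimer.

Step 12
Reactants: 23 3-hydroxy-4,5-dimethoxybenzaldehyde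
Product: 24 3,4-dimethoxy-5-(methoxymethoxy)benzaldehyde
Conditions: MOMCl, iPr2NEt, CH2Cl2, 0 °C → rt
Reagents that add atoms: chloromethyl methyl ether, COCCl
Why: Williamson-type O-alkylation of the phenol masks it before the peracid step.

Step 13
Reactants: 24 3,4-dimethoxy-5-(methoxymethoxy)benzaldehyde
Product: 26 3,4-dimethoxy-5-(methoxymethoxy)phenol, via aryl formate 25 (not isolated)
Conditions: mCPBA, CH2Cl2, 0 °C → rt; then K2CO3 (cat.), MeOH, rt
Reagents that add atoms: 3-chloroperoxybenzoic acid, O=C(OO)c1cccc(Cl)c1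
Why: In the Baeyer–Villiger oxidation of this electron-rich benzaldehyde the para-methoxy-activated aryl group migrates in preference to hydrogen, and the labile formate is removed by methanolysis.

Step 14
Reactants: 26 3,4-dimethoxy-5-(methoxymethoxy)phenol
Product: 27 1,2-dimethoxy-3,5-bis(methoxymethoxy)benzene
Conditions: MOMCl, iPr2NEt, CH2Cl2, 0 °C → rt
Reagents that add atoms: chloromethyl methyl ether, COCCl
Why: A second Williamson-type O-alkylation gives the arene in which one C–H is flanked by two metal-directing MOM ethers.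

Step 15
Reactants: 27 1,2-dimethoxy-3,5-bis(methoxymethoxy)benzene; 22 (1R,5R,6R)-4-methyl-5-(3-methylbut-2-en-1-yl)-6-phenylcyclohex-3-ene-1-carbaldehyde
Product: 29 [2,6-bis(methoxymethoxy)-3,4-dimethoxyphenyl][(1R,5R,6R)-4-methyl-5-(3-methylbut-2-en-1-yl)-6-phenylcyclohex-3-en-1-yl]methanol (both carbinol epimers), via aryllithium 28 (not isolated)
Conditions: n-BuLi, THF, 0 °C; then 22, −78 → 0 °C
Reagents that add atoms: n-butyllithium, [Li]CCCC (lithium, found in 28 only)
Why: Directed ortho-metalation removes the doubly coordinated, most acidic hydrogen between the two MOM ethers, and the aryllithium adds 1,2 to the aldehyde, the uncontrolled carbinol centre being erased in the next step.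

Step 16
Reactants: 29 [2,6-bis(methoxymethoxy)-3,4-dimethoxyphenyl][(1R,5R,6R)-4-methyl-5-(3-methylbut-2-en-1-yl)-6-phenylcyclohex-3-en-1-yl]methanol
Product: 30 [2,6-bis(methoxymethoxy)-3,4-dimethoxyphenyl][(1R,5R,6R)-4-methyl-5-(3-methylbut-2-en-1-yl)-6-phenylcyclohex-3-en-1-yl]methanone
Conditions: DMP, CH2Cl2, rt
Reagents that add atoms: none
Why: Dess–Martin oxidation tolerates hindered benzylic alcohols, alkenes and MOM ethers, and C1, now α to the ketone, already carries the equatorial acyl group trans to phenyl that equilibration would favour.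

Step 17
Reactants: 30 [2,6-bis(methoxymethoxy)-3,4-dimethoxyphenyl][(1R,5R,6R)-4-methyl-5-(3-methylbut-2-en-1-yl)-6-phenylcyclohex-3-en-1-yl]methanone
Product: 31 (2,6-dihydroxy-3,4-dimethoxyphenyl)[(1R,5R,6R)-4-methyl-5-(3-methylbut-2-en-1-yl)-6-phenylcyclohex-3-en-1-yl]methanone (EANPDB:ANNO_00018)
Conditions: HCl (cat.), MeOH, 40 °C
Reagents that add atoms: none
Why: Acid-catalysed acetal methanolysis cleaves both MOM ethers, which are activated by the ortho carbonyl group, under conditions mild enough for the two trisubstituted alkenes and the methyl ethers.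

Compound list
1 | phenylacetylene | C#Cc1ccccc1 | starting material
2 | 3-methylbut-2-enal | CC(C)=CC=O | starting material
3 | ethyl(phenylethynyl)zinc | CC[Zn]C#Cc1ccccc1 | intermediate
4 | (3S)-5-methyl-1-phenylhex-4-en-1-yn-3-ol | O[C@@H](C=C(C)C)C#Cc1ccccc1 | intermediate
5 | cyclic alkenylalanate from 4 (five-membered O–Al–C(Ph)=CH–CH ring, two 2-methoxyethoxy ligands, sodium salt, carbinol configuration of 4 retained) | CC(C)=C[C@H]1C=C(c2ccccc2)[Al-](OCCOC)(OCCOC)O1.[Na+] | intermediate
6 | (1E,3R)-5-methyl-1-phenylhexa-1,4-dien-3-ol | O[C@@H](C=C(C)C)/C=C/c1ccccc1 | intermediate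
7 | but-2-yn-1-ol | CC#CCO | starting material
8 | cyclic alkenylalanate from 7 (five-membered O–Al–C(CH3)=CH–CH2 ring, two 2-methoxyethoxy ligands, sodium salt) | CC1=CCO[Al-]1(OCCOC)OCCOC.[Na+] | intermediate
9 | (2Z)-3-iodobut-2-en-1-ol | C/C(I)=C/CO | intermediate
10 | (2Z)-1-bromo-3-iodobut-2-ene | C/C(I)=C/CBr | intermediate
11 | tert-butyl acetate | CC(=O)OC(C)(C)C | starting material
12 | lithium enolate of tert-butyl acetate | C=C([O-])OC(C)(C)C.[Li+] | intermediate
13 | tert-butyl (4Z)-5-iodohex-4-enoate | C/C(I)=C/CCC(=O)OC(C)(C)C | intermediate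
14 | (4Z)-5-iodohex-4-enoic acid | C/C(I)=C/CCC(=O)O | intermediate
15 | (1E,3R)-5-methyl-1-phenylhexa-1,4-dien-3-yl (4Z)-5-iodohex-4-enoate | C/C(I)=C/CCC(=O)O[C@@H](C=C(C)C)/C=C/c1ccccc1 | intermediate
16 | lithium E(O)-enolate of 15 (iodobutenyl chain trans to OLi) | C/C(I)=C/C/C=C(/[O-])O[C@@H](C=C(C)C)/C=C/c1ccccc1.[Li+] | intermediate
17 | (E)-trimethylsilyl ketene acetal of 15 (iodobutenyl chain trans to OSiMe3) | C/C(I)=C/C/C=C(/O[Si](C)(C)C)O[C@@H](C=C(C)C)/C=C/c1ccccc1 | intermediate
18 | trimethylsilyl (2R,3R,4E)-2-[(2Z)-3-iodobut-2-en-1-yl]-7-methyl-3-phenylocta-4,6-dienoate | C[Si](C)(C)OC(=O)[C@H](C/C=C(\I)C)[C@H](c1ccccc1)/C=C/C=C(C)C | intermediate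
19 | (2R,3R,4E)-2-[(2Z)-3-iodobut-2-en-1-yl]-7-methyl-3-phenylocta-4,6-dienoic acid | OC(=O)[C@H](C/C=C(\I)C)[C@H](c1ccccc1)/C=C/C=C(C)C | intermediate
20 | methyl (2R,3R,4E)-2-[(2Z)-3-iodobut-2-en-1-yl]-7-methyl-3-phenylocta-4,6-dienoate | COC(=O)[C@H](C/C=C(\I)C)[C@H](c1ccccc1)/C=C/C=C(C)C | intermediate
21 | methyl (1R,5R,6R)-4-methyl-5-(3-methylbut-2-en-1-yl)-6-phenylcyclohex-3-ene-1-carboxylate | COC(=O)[C@@H]1CC=C(C)[C@H](CC=C(C)C)[C@H]1c1ccccc1 | intermediate
22 | (1R,5R,6R)-4-methyl-5-(3-methylbut-2-en-1-yl)-6-phenylcyclohex-3-ene-1-carbaldehyde | O=C[C@@H]1CC=C(C)[C@H](CC=C(C)C)[C@H]1c1ccccc1 | intermediate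
23 | 3-hydroxy-4,5-dimethoxybenzaldehyde | COc1cc(C=O)cc(O)c1OC | starting material
24 | 3,4-dimethoxy-5-(methoxymethoxy)benzaldehyde | COCOc1cc(C=O)cc(OC)c1OC | intermediate
25 | 3,4-dimethoxy-5-(methoxymethoxy)phenyl formate | COCOc1cc(OC=O)cc(OC)c1OC | intermediate
26 | 3,4-dimethoxy-5-(methoxymethoxy)phenol | COCOc1cc(O)cc(OC)c1OC | intermediate
27 | 1,2-dimethoxy-3,5-bis(methoxymethoxy)benzene | COCOc1cc(OCOC)cc(OC)c1OC | intermediate
28 | [2,6-bis(methoxymethoxy)-3,4-dimethoxyphenyl]lithium | [Li]c1c(OCOC)cc(OC)c(OC)c1OCOC | intermediate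
29 | [2,6-bis(methoxymethoxy)-3,4-dimethoxyphenyl][(1R,5R,6R)-4-methyl-5-(3-methylbut-2-en-1-yl)-6-phenylcyclohex-3-en-1-yl]methanol, both carbinol epimers | OC(c1c(OCOC)cc(OC)c(OC)c1OCOC)[C@@H]1CC=C(C)[C@H](CC=C(C)C)[C@H]1c1ccccc1 | intermediate
30 | [2,6-bis(methoxymethoxy)-3,4-dimethoxyphenyl][(1R,5R,6R)-4-methyl-5-(3-methylbut-2-en-1-yl)-6-phenylcyclohex-3-en-1-yl]methanone | COCOc1cc(OC)c(OC)c(OCOC)c1C(=O)[C@@H]1CC=C(C)[C@H](CC=C(C)C)[C@H]1c1ccccc1 | intermediate
31 | (2,6-dihydroxy-3,4-dimethoxyphenyl)[(1R,5R,6R)-4-methyl-5-(3-methylbut-2-en-1-yl)-6-phenylcyclohex-3-en-1-yl]methanone | COc1cc(O)c(C(=O)[C@@H]2CC=C(C)[C@H](CC=C(C)C)[C@H]2c2ccccc2)c(O)c1OC | target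

Total step count: 17
Longest linear sequence: 12 steps (steps 3–11, then 15–17)

Steps most likely to fail

**Step 10**
- Process at risk: 1,5-transfer of the benzylic and dienylic C6 hydrogen to the C4 vinyl radical may compete with ring closure. Hydrogen delivery at the tertiary end C3′ of the allyl radical may also erode the prenyl regiochemistry. Neither competition responds to the stannane concentration.
- Approach: the fallback makes the same C4–C5 bond by a closed-shell mechanism on an activated acceptor.
- Route: it sets out from 20. Chemoselective dihydroxylation of the electron-rich terminal trisubstituted alkene (OsO4 cat., NMO, acetone/H2O) should give methyl (2R,3R,4E)-6,7-dihydroxy-2-[(2Z)-3-iodobut-2-en-1-yl]-7-methyl-3-phenyloct-4-enoate F1. NaIO4 cleavage should then give methyl (2R,3R,4E)-2-[(2Z)-3-iodobut-2-en-1-yl]-6-oxo-3-phenylhex-4-enoate F2.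
- Ring closure: a palladium-catalysed reductive Heck cyclisation (Pd(OAc)2, PPh3, HCO2H, Et3N, DMF) closes the same ring 6-exo by carbopalladation of C5=C1′. No radical is present, so no hydrogen-atom transfer can occur, and the palladium enolate can be reduced only at C1′. The product is methyl (1R,5R,6R)-4-methyl-5-(2-oxoethyl)-6-phenylcyclohex-3-ene-1-carboxylate F3.
- Return: Wittig olefination with isopropylidenetriphenylphosphorane F4 (from isopropyltriphenylphosphonium iodide and n-BuLi, THF, −78 → 0 °C) rebuilds the prenyl group and comes back to the route at 21.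

**Step 8**
- Process at risk: a competing [3,3] shift through the 2-methylpropenyl arm; leakage through the Z(O)-enolate or a boat transition state, which lowers anti selectivity; and ionisation or allylic transposition of the doubly allylic ester, which lowers enantiopurity.
- Approach: the fallback replaces chirality transfer by auxiliary control. C5–C6 is made by conjugate addition and C1–C2 by alkylation.
- Route: it sets out from 10 and 2. (4R)-4-Phenyl-1,3-oxazolidin-2-one is N-acylated (n-BuLi, cinnamoyl chloride, THF) to (4R)-4-phenyl-3-[(2E)-3-phenylprop-2-enoyl]-1,3-oxazolidin-2-one F5. Takai olefination of 2 (CHI3, CrCl2, THF) gives (1E)-1-iodo-4-methylpenta-1,3-diene F6, and iodine–magnesium exchange (iPrMgCl·LiCl) gives [(1E)-4-methylpenta-1,3-dien-1-yl]magnesium chloride F7.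
- Stereocontrol: CuBr·SMe2-promoted conjugate addition of F7 to the chelated s-cis form of F5 takes place on the face away from the auxiliary phenyl group. It gives (4R)-3-[(3S,4E)-7-methyl-3-phenylocta-4,6-dienoyl]-4-phenyl-1,3-oxazolidin-2-one F8. Evans alkylation (NaHMDS, THF, −78 °C, then 10) on the same open face gives (4R)-3-{(2R,3R,4E)-2-[(2Z)-3-iodobut-2-en-1-yl]-7-methyl-3-phenylocta-4,6-dienoyl}-4-phenyl-1,3-oxazolidin-2-one F9.
- Return: LiOH/H2O2 (THF/H2O, 0 °C) removes the auxiliary and comes back to the route at 19.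

**Step 15**
- Process at risk: deprotonation of the α-branched aldehyde by the basic aryllithium, slow addition of a nucleophile flanked by two ortho substituents, and incomplete lithiation.
- Approach: the fallback joins the fragments by acylative cross-coupling at the ketone oxidation level.
- Route: it sets out from 21 and 28. Saponification of 21 (LiOH, THF/MeOH/H2O, 50 °C) gives (1R,5R,6R)-4-methyl-5-(3-methylbut-2-en-1-yl)-6-phenylcyclohex-3-ene-1-carboxylic acid F10. Oxalyl chloride with catalytic DMF (CH2Cl2, 0 °C) gives (1R,5R,6R)-4-methyl-5-(3-methylbut-2-en-1-yl)-6-phenylcyclohex-3-ene-1-carbonyl chloride F11. Transmetalation of 28 with ZnCl2 gives the far less basic [2,6-bis(methoxymethoxy)-3,4-dimethoxyphenyl]zinc chloride F12.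
- Return: Negishi acylation of F12 with F11 (Pd(PPh3)4 cat., THF) comes back to the route at 30 and makes steps 11 and 16 unnecessary.

Further compounds
F1 | step 10 | methyl (2R,3R,4E)-6,7-dihydroxy-2-[(2Z)-3-iodobut-2-en-1-yl]-7-methyl-3-phenyloct-4-enoate (both C6 epimers) | COC(=O)[C@H](C/C=C(\I)C)[C@H](c1ccccc1)/C=C/C(O)C(C)(C)O
F2 | step 10 | methyl (2R,3R,4E)-2-[(2Z)-3-iodobut-2-en-1-yl]-6-oxo-3-phenylhex-4-enoate | COC(=O)[C@H](C/C=C(\I)C)[C@H](c1ccccc1)/C=C/C=O
F3 | step 10 | methyl (1R,5R,6R)-4-methyl-5-(2-oxoethyl)-6-phenylcyclohex-3-ene-1-carboxylate | COC(=O)[C@@H]1CC=C(C)[C@H](CC=O)[C@H]1c1ccccc1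
F4 | step 10 | isopropylidenetriphenylphosphorane | CC(C)=P(c1ccccc1)(c1ccccc1)c1ccccc1
F5 | step 8 | (4R)-4-phenyl-3-[(2E)-3-phenylprop-2-enoyl]-1,3-oxazolidin-2-one | O=C(/C=C/c1ccccc1)N1C(=O)OC[C@H]1c1ccccc1
F6 | step 8 | (1E)-1-iodo-4-methylpenta-1,3-diene | CC(C)=C/C=C/I
F7 | step 8 | [(1E)-4-methylpenta-1,3-dien-1-yl]magnesium chloride | CC(C)=C/C=C/[Mg]Cl
F8 | step 8 | (4R)-3-[(3S,4E)-7-methyl-3-phenylocta-4,6-dienoyl]-4-phenyl-1,3-oxazolidin-2-one | O=C(C[C@H](c1ccccc1)/C=C/C=C(C)C)N1C(=O)OC[C@H]1c1ccccc1
F9 | step 8 | (4R)-3-{(2R,3R,4E)-2-[(2Z)-3-iodobut-2-en-1-yl]-7-methyl-3-phenylocta-4,6-dienoyl}-4-phenyl-1,3-oxazolidin-2-one | O=C([C@H](C/C=C(\I)C)[C@H](c1ccccc1)/C=C/C=C(C)C)N1C(=O)OC[C@H]1c1ccccc1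
F10 | step 15 | (1R,5R,6R)-4-methyl-5-(3-methylbut-2-en-1-yl)-6-phenylcyclohex-3-ene-1-carboxylic acid | OC(=O)[C@@H]1CC=C(C)[C@H](CC=C(C)C)[C@H]1c1ccccc1
F11 | step 15 | (1R,5R,6R)-4-methyl-5-(3-methylbut-2-en-1-yl)-6-phenylcyclohex-3-ene-1-carbonyl chloride | ClC(=O)[C@@H]1CC=C(C)[C@H](CC=C(C)C)[C@H]1c1ccccc1
F12 | step 15 | [2,6-bis(methoxymethoxy)-3,4-dimethoxyphenyl]zinc chloride | Cl[Zn]c1c(OCOC)cc(OC)c(OC)c1OCOC
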